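The closed, stirred vessel holds G and Q at one temperature, and Z is read as a fraction of the G charged.

| flask | G | Q | temperature | remark | time |
|---|---|---|---|---|---|
| Saturday's | 0.035 M | 0.15 M | 0 °C | run made earlier |  |
| Friday's | 0.071 M | 0.15 M | 12 °C | run made earlier |  |
| Thursday's | 0.11 M | 0.15 M | 0 °C | run made earlier |  |
| south | 0.15 M | 0.150 M | 20 °C |  | 20 h |
| west | 0.040 M | 0.150 M | 5 °C |  | 20 h |

| run | time / h | Z / % |
|---|---|---|
| Saturday's | 2.50 | 1.0 |
| Saturday's | 6.00 | 1.4 |
| Saturday's | 15.0 | 3.8 |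
| Saturday's | 20.0 | 3.8 |
| Saturday's | 25.0 | 2.3 |
| Friday's | 0.833 | 2.3 |
| Friday's | 1.50 | 0 |
| Friday's | 3.00 | 4.2 |
| Friday's | 5.00 | 5.1 |
| Friday's | 10.0 | 8.4 |
| Thursday's | 2.50 | 0 |
| Thursday's | 4.00 | 0.5 |
| Thursday's | 8.00 | 1.7 |
| Thursday's | 15.0 | 5.6 |
| Thursday's | 25.0 | 4.7 |

(scatter of a reading: 1 percentage point)

1. which one finishes higher in amount of Z, in percent of the G charged ("neither" within 2 percentage points) (south / west / neither)
2. amount of Z at the end, in percent of the G charged, south
3. amount of Z at the end, in percent of the G charged, west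



Early in a run, time divided by Z is the time a whole charge takes at that pace. Saturday's 3.8 % at 15.0 h gives 395 h at 0 °C, and Friday's 8.4 % at 10.0 h gives 119 h at 12 °C. With one factor per degree, south has 53.5 h and west 240 h. If G leaves by this route and no other, the fraction left is the exponential of minus time over that figure, so Z reaches 31.2 % in south and 8.01 % in west.

The weak link is the figure at 0 °C, which rests on one reading, and at 25.0 h Saturday's 2.3 % lies below its line. A line through the origin over both runs at that temperature gives 532 h. West then has 285 h as its Z-lifetime, the first-order lifetime of G toward Z, and south has 43.9 h. Still assuming that G leaves by no other route, this reckoning puts Z at 36.6 % in south and 6.77 % in west.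

The forecast names south, with 18 % there and 5.5 % in west, lower in south than this reckoning, on the ground that "Loss of Z will also speed up".

The flask gives south as the higher, at 24.9 % against 6.26 % in west.

    G → Z (k = 0.0352 h⁻¹, Ea = 99.0 kJ mol⁻¹)
    2 G ⇌ E (K = 17.0 L mol⁻¹, k = 0.157 L mol⁻¹ h⁻¹, Ea = 67.0 kJ mol⁻¹, ΔH = −73.0 kJ mol⁻¹)
    G + Q → L (k = 0.475 L mol⁻¹ h⁻¹, Ea = 66.0 kJ mol⁻¹)
    G + Z → D (k = 0.0387 L mol⁻¹ h⁻¹, Ea = 60.0 kJ mol⁻¹)
    G ⇌ X (K = 6.04, k = 0.0107 h⁻¹, Ea = 103 kJ mol⁻¹, ΔH = −34.0 kJ mol⁻¹)
    (constants at 20 °C)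

In south, G to Z and G + Q to L ran side by side while G fell to 28.2 % at 10.0 h and 11.3 % at 20.0 h, and L stood at 40.2 % beside Z at 24.9 %. In west the same pair ran with G still at 62.8 % at 20.0 h. The fraction of G summed over time in straight pieces between these times, divided by each flask's reckoned Z-lifetime, comes to 19.1 % in south and 5.62 % in west. Read at 72.0 h, the west charge holds G at 21.4 %, that sum is 13.3 %, and Z stands at 14.0 %.

The numbers in the tables are calculated on assumed constants; the scatter is artificial.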